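The ratio we go by is dawn's to summer's. At 85 °C dawn carried 1.50 times summer's charge of solid substrate, yet at 8.00 min its [target] read 1.04 times summer's, and at 5.00 min summer had lost 0.0990 M of solid substrate and dawn 0.0990 M. So in these two runs the [target] reached in a given time did not follow the solid charged (in the usual term, zero order in the solid charge), and a percentage is that [target] divided by the charge.

For the next hand at the bench: each flask starts with the solid substrate undissolved, the reagent and the third substrate go in as the table tells for each flask, and the reading we want comes at 12 min.

| flask | solid substrate | reagent | second substrate | third substrate | temperature | remark | time |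
|---|---|---|---|---|---|---|---|
| summer | 0.30 M | 0.45 M | 0.060 M | 0.30 M | 85 °C | run made earlier |  |
| noon | 0.20 M | 0.45 M | 0.060 M | 0.30 M | 96 °C | run made earlier |  |
| dawn | 0.45 M | 0.45 M | 0.060 M | 0.30 M | 85 °C | run made earlier |  |
| Monday's | 0.30 M | 0.450 M (fed, over 30 s) | 0.0600 M | 0.300 M | 90 °C | all else is in the flask from the start; the feed brings no volume worth counting | 12 min |
| Tuesday's | 0.30 M | 0.450 M | 0.0600 M | 0.300 M | 90 °C | everything together at the start | 12 min |
| Friday's | 0.30 M | 0.450 M | 0.0600 M | 0.300 M (fed, over 5.0 min) |  | the addition at 50 °C, then warmed to 90 °C; the feed brings no volume worth counting | 12 min |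
| Thursday's | 0.30 M | 0.450 M | 0.0600 M | 0.300 M |  | everything together at the start at 50 °C, warmed to 90 °C at 5.0 min | 12 min |
| Sunday's | 0.30 M | 0.450 M | 0.0600 M | 0.300 M (fed, over 5.0 min) | 90 °C | all else is in the flask from the start; the feed brings no volume worth counting | 12 min |

| run | time / min | target / % | solid substrate / % |
|---|---|---|---|
| summer | 2.50 | 5 | 79 |
| summer | 5.00 | 15 | 67 |
| summer | 8.00 | 23 | 58 |
| summer | 10.0 | 27 | 45 |
| summer | 12.0 | 29 | 40 |
| noon | 0.667 | 1 | 88 |
| noon | 2.00 | 11 | 70 |
| noon | 3.00 | 17 | 62 |
| noon | 5.00 | 26 | 41 |
| noon | 8.00 | 44 | 18 |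
| dawn | 0.667 | 2 | 95 |
| dawn | 2.00 | 2 | 90 |
| dawn | 3.00 | 5 | 84 |
| dawn | 5.00 | 9 | 78 |
| dawn | 8.00 | 16 | 68 |

(readings scatter by 1.5 percentage points)

- which flask leads in amount of target, in percent of the solid substrate charged ("all alike" within 1.5 percentage points) (Monday's / Tuesday's / Friday's / Thursday's / Sunday's / all alike)
- how much target is there at the end, in percent of the solid substrate charged: Monday's
- how much target is there at the end, in percent of the solid substrate charged: Tuesday's
- how much target is there at the end, in percent of the solid substrate charged: Friday's
- how much target is there at the end, in percent of the solid substrate charged: Thursday's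
- how much target is there at the end, in percent of the solid substrate charged: Sunday's

- solid substrate is a solid; its amount is given per volume of the solution
- at the start none of the solid substrate is in solution

Since 90 °C lies nearly midway between 85 °C and 96 °C, we take the mean of summer's and noon's [target] at 8.00 min, which the ratio allows although their charges differ, and carry it forward by summer's own growth:

mean [target] at 8.00 min = 0.0785 M

growth from 8.00 min to 12.0 min = 1.26

product = 0.0990 M

We call this product the litre yield, the [target] a flask at 90 °C holds at 12 min at the charges tried. Over 0.30 M it gives 33.0 %, our own figure for Tuesday's, and for Monday's too on our assumption that a reagent feed over 30 s changes little, which no run tried; we set none for the flasks fed over 5.0 min or started at 50 °C, since no run tried those either. Leave the solid charge alone: dawn's percentage at 8.00 min read 16 % against summer's 23 %.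

The forecast named Tuesday's as leader, with 32 % for Monday's, 32 % for Tuesday's, 20 % for Friday's, 21 % for Thursday's and 30 % for Sunday's, holding that "Five cold minutes lose dissolution time".

The flasks give 33.5 % for Monday's, 33.1 % for Tuesday's, 31.4 % for Friday's, 30.9 % for Thursday's and 37.2 % for Sunday's, so Sunday's leads.

    starting material + reagent → target (k = 0.0180 L mol⁻¹ s⁻¹, Ea = 76.0 kJ mol⁻¹)
    second substrate + reagent → second product (k = 0.227 L mol⁻¹ s⁻¹, Ea = 74.0 kJ mol⁻¹)
    third substrate + reagent → third product (k = 0.00646 L mol⁻¹ s⁻¹, Ea = 54.0 kJ mol⁻¹)
    target ⇌ isomer of the product (K = 0.277, k = 0.00140 s⁻¹, Ea = 105 kJ mol⁻¹, ΔH = −29.0 kJ mol⁻¹)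
    solid substrate ⇌ starting material, rate k5*(cs5 - [starting material]) while solid is left; crystals form when [starting material] > cs5 (solubility = 0.100 M, k = 0.00582 s⁻¹)
    (constants at 90 °C)

A neighbour of Thursday's, changed in one setting, holds 0.75 M of solid substrate. The litre yield was reckoned for a flask held at 90 °C, so here we stretch it to a cold start and to a charge larger than any tried; over that charge it gives 13.2 %, and the neighbour ends at 12.3 %, which is 0.0923 M of target against 0.0927 M in Thursday's.

(The data stem from a simulated flask on assumed constants; scatter was added.)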